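**Retrosynthetic overview**

1. Structural feature: ring C (third ring from the 2,4,6-trihydroxyphenoxy ring A) carries oxygen on C1 and C3–C6 and hydrogen only on C2. C3–C6 with their four oxygens are the four carbons of squaric acid, and C1(O–ring B)–C2(H) is the two-carbon unit of an aryl vinyl ether of the AB phenol.
2. Key disconnection: the C6–C1 bond of ring C. Ring C opens to racemic 4-[(Z)-2-(AB-aryloxy)ethenyl]-2,3-bis(benzyloxy)-4-(methoxymethoxy)cyclobut-2-en-1-one, made from dibenzyl squarate and the lithium aryloxyacetylide of the AB phenol (through its dichlorovinyl ether from trichloroethylene), then acetal protection and semi-hydrogenation.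
3. Design points: a 2-aryloxyvinyllithium with lithium anti to oxygen would expel aryloxide, so the two carbons arrive as the acetylide and the alkene is Z (its geometry disappears on aromatisation). The carbinol oxygen carries a methoxymethyl group, not a silyl group, because it must outlast four phosphate-mediated copper couplings in the presence of phenoxides.
4. Remaining disconnections: every other diaryl ether joins a 2,6-dioxygenated (hindered) phenol oxygen to an unhindered aryl carbon. Each is formed by CuI-catalysed coupling of the growing phenol with a formyl-activated aryl bromide, and Baeyer–Villiger oxidation of the formyl group then uncovers the next hindered phenol.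
5. Ring order: A + B (steps 1–5), ring C by the electrocyclic cascade (steps 6–11), then D, E, F and G one at a time (steps 12–20), acetal cleavage and global hydrogenolysis (steps 21–22).

Key step: step 11

Remark: 16, 17 and 18 are racemates at the carbinol carbon, the only stereocentre of the route; it is destroyed in step 11 and the target is achiral. In names, "AB-aryloxy", "ABC-aryloxy" and so on mean the aryloxy group left when the phenol of that name (9, 21, 24, 30, 33) loses its hydroxyl hydrogen.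

**Route**

Step 1
Reactants: 1 2,4,6-trihydroxybenzaldehyde
Product: 2 2,4,6-tris(benzyloxy)benzaldehyde
Conditions: BnBr (3.5 equiv), K2CO3, DMF, 60 °C
Reagents that add atoms: benzyl bromide, BrCc1ccccc1
Why: Williamson ether synthesis; the formyl group damps C-alkylation of the phloroglucinol ring, so all three phenoxides are O-benzylated, the two chelated ortho hydroxyls reacting last on warming.

Step 2
Reactants: 2 2,4,6-tris(benzyloxy)benzaldehyde
Product: 4 2,4,6-tris(benzyloxy)phenol (ring A phenol), via aryl formate 3 (not isolated)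
Conditions: mCPBA, CH2Cl2, 0 °C to rt; then K2CO3, MeOH/THF, rt
Reagents that add atoms: meta-chloroperoxybenzoic acid (mCPBA), O=C(OO)c1cccc(Cl)c1
Why: Baeyer–Villiger oxidation in which the electron-rich trialkoxyaryl group migrates in preference to hydrogen, followed by methanolysis of the formate.

Step 3
Reactants: 5 4-bromo-2,6-difluorobenzaldehyde
Product: 6 4-bromo-2,6-bis(benzyloxy)benzaldehyde
Conditions: BnOH (2.1 equiv), NaH, THF, 0 to 50 °C
Reagents that add atoms: benzyl alcohol, OCc1ccccc1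
Why: Nucleophilic aromatic substitution (SNAr) of the two fluorides ortho to the formyl group by benzyloxide; fluoride is by far the better leaving group in addition–elimination, so the para bromide is kept.

Step 4
Reactants: 4 2,4,6-tris(benzyloxy)phenol; 6 4-bromo-2,6-bis(benzyloxy)benzaldehyde
Product: 7 AB aldehyde 2,6-bis(benzyloxy)-4-[2,4,6-tris(benzyloxy)phenoxy]benzaldehyde
Conditions: CuI (10 mol%), picolinic acid (20 mol%), K3PO4, DMSO, 90 °C
Reagents that add atoms: none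
Why: Ullmann-type diaryl ether synthesis; the picolinate-ligated copper catalyst accepts 2,6-disubstituted phenoxides, and the bromide is unhindered and activated by the para formyl group.

Step 5
Reactants: 7 AB aldehyde
Product: 9 AB phenol 2,6-bis(benzyloxy)-4-[2,4,6-tris(benzyloxy)phenoxy]phenol, via aryl formate 8 (not isolated)
Conditions: mCPBA, CH2Cl2, 0 °C to rt; then K2CO3, MeOH/THF, rt
Reagents that add atoms: meta-chloroperoxybenzoic acid (mCPBA), O=C(OO)c1cccc(Cl)c1
Why: Baeyer–Villiger oxidation of a 2,4,6-trioxygenated benzaldehyde (aryl migration) and formate methanolysis give the hindered ring B phenol.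

Step 6
Reactants: 9 AB phenol; 10 trichloroethylene
Product: 11 (E)-1,2-dichloroethenyl ether of AB phenol
Conditions: K2CO3, DMF, 70 °C
Reagents that add atoms: none
Why: Base turns trichloroethylene into dichloroacetylene, to which the phenoxide adds and is protonated anti (addition–elimination route to 1,2-dichlorovinyl ethers); the small electrophile tolerates the two ortho benzyloxy groups.

Step 7
Reactants: 12 squaric acid
Product: 13 dibenzyl squarate (3,4-bis(benzyloxy)cyclobut-3-ene-1,2-dione)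
Conditions: BnOH (3 equiv), toluene, reflux, Dean–Stark
Reagents that add atoms: benzyl alcohol, OCc1ccccc1
Why: Azeotropic Fischer-type esterification; squaric acid is a strong vinylogous acid that catalyses its own diester formation once water is removed.

Step 8
Reactants: 11 (E)-1,2-dichloroethenyl ether of AB phenol; 13 dibenzyl squarate
Product: 16 racemic 4-[(AB-aryloxy)ethynyl]-2,3-bis(benzyloxy)-4-hydroxycyclobut-2-en-1-one, via chloroethynyl ether 14 (not isolated), via lithium acetylide 15 (not isolated)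
Conditions: n-BuLi (2.1 equiv), THF, −78 to −40 °C; then 13, THF, −78 °C; aq NH4Cl
Reagents that add atoms: none
Why: n-BuLi removes the vinyl hydrogen, loss of LiCl gives chloroalkyne 14 and chlorine–lithium exchange gives acetylide 15, whose 1,2-addition to one carbonyl of the symmetrical squarate (the usual mode for organolithiums at −78 °C) creates the carbinol centre as a racemate that needs no control because it vanishes in step 11.

Step 9
Reactants: 16 racemic alkynyl carbinol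
Product: 17 racemic 4-[(AB-aryloxy)ethynyl]-2,3-bis(benzyloxy)-4-(methoxymethoxy)cyclobut-2-en-1-one
Conditions: MOMCl, iPr2NEt, Bu4NI (cat.), CH2Cl2, 0 °C to rt
Reagents that add atoms: chloromethyl methyl ether, COCCl
Why: O-alkylation of the tertiary alcohol by the reactive α-chloro ether under amine-buffered conditions (acetal protection); acid, which would turn the hydroxycyclobutenone into a cyclobutenedione, is avoided.

Step 10
Reactants: 17 racemic alkynyl acetal
Product: 18 racemic 4-[(Z)-2-(AB-aryloxy)ethenyl]-2,3-bis(benzyloxy)-4-(methoxymethoxy)cyclobut-2-en-1-one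
Conditions: H2 (1 atm), Pd/CaCO3 poisoned with Pb(OAc)2 (Lindlar catalyst), quinoline, EtOAc, rt
Reagents that add atoms: none
Why: Lindlar semi-hydrogenation delivers hydrogen syn to the electron-rich ynol ether and gives the (Z)-enol ether; the poisoned catalyst leaves benzyl ethers and the tetrasubstituted enone double bond untouched.

Step 11
Reactants: 18 racemic (Z)-aryloxyvinyl cyclobutenone
Product: 21 ABC phenol 2-(AB-aryloxy)-5,6-bis(benzyloxy)-4-(methoxymethoxy)phenol, via dienylketene 19 (not isolated), via cyclohexadienone 20 (not isolated)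
Conditions: toluene (0.01 M, degassed), 110 °C
Reagents that add atoms: none
Why: Heating opens the cyclobutenone by conrotatory 4π cleavage of the C1–C4 bond to dienylketene 19, in which the acetal oxygen on the former carbinol carbon has turned outward and the (Z)-aryloxyvinyl group inward, so that ketene and vinyl ether are cis. The ketene carbon then bonds to the aryloxy-bearing vinyl carbon in a thermal disrotatory 6π electrocyclisation, which closes ring C as a six-membered carbocycle (C6–C1 bond of ring C) and gives cyclohexa-2,4-dienone 20; enolisation of its CH(OAr) hydrogen aromatises the ring to phenol 21. The closest known reaction is the Moore rearrangement of squarate-derived 4-alkenyl-4-alkoxy- or 4-silyloxycyclobutenones to mono-protected hydroquinones. The only new stereocentre is the transient sp3 carbon of 20, which is removed by tautomerisation, and the racemic carbinol centre of 18 is destroyed in the ring opening. The selectivity needed is torquoselectivity, secured by the donor oxygen on the carbinol carbon, which prefers outward rotation; an inward oxygen would give a ketene that cannot close and simply recloses to 18. The inward-pointing aryloxy group of the Z terminus meets no substituent on the linear ketene carbon, so closure is not blocked, and all five oxygens arrive in place with only the C6 hydroxyl free.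

Step 12
Reactants: 21 ABC phenol; 6 4-bromo-2,6-bis(benzyloxy)benzaldehyde
Product: 22 ABCD aldehyde 2,6-bis(benzyloxy)-4-(ABC-aryloxy)benzaldehyde
Conditions: CuI (20 mol%), picolinic acid (40 mol%), K3PO4, DMSO, 90 °C, argon
Reagents that add atoms: none
Why: Ullmann-type diaryl ether synthesis as in step 4; only the C6 hydroxyl of ring C is free, the bromide is unhindered and para-formyl activated, and the acetal is inert to phosphate base.

Step 13
Reactants: 22 ABCD aldehyde
Product: 24 ABCD phenol 2,6-bis(benzyloxy)-4-(ABC-aryloxy)phenol, via aryl formate 23 (not isolated)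
Conditions: mCPBA, CH2Cl2, 0 °C; then K2CO3, MeOH/THF, rt
Reagents that add atoms: meta-chloroperoxybenzoic acid (mCPBA), O=C(OO)c1cccc(Cl)c1
Why: Baeyer–Villiger oxidation with aryl migration and formate methanolysis, as in step 5; benzyl ethers and the acetal are stable to the peracid.

Step 14
Reactants: 25 1,3-bis(benzyloxy)-5-bromobenzene
Product: 27 2-bromo-4,6-bis(benzyloxy)benzaldehyde, via iminium chloride 26 (not isolated)
Conditions: POCl3, DMF, 0 to 80 °C; then aq NaOAc
Reagents that add atoms: N,N-dimethylformamide, CN(C)C=O; water, O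
Why: Vilsmeier–Haack formylation; the position next to bromine is para to one benzyloxy group, ortho to the other and less shielded than the position between the two benzyloxy groups, so the 2-bromo-4,6-dialkoxy aldehyde should predominate (the minor regioisomer would be compound 6).

Step 15
Reactants: 24 ABCD phenol; 27 2-bromo-4,6-bis(benzyloxy)benzaldehyde
Product: 28 ABCDE aldehyde 2-(ABCD-aryloxy)-4,6-bis(benzyloxy)benzaldehyde
Conditions: CuI (20 mol%), picolinic acid (40 mol%), K3PO4, DMSO, 90 °C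
Reagents that add atoms: none
Why: Ullmann-type coupling; the bromide ortho to the formyl group is activated for reaction at copper, and the 2,6-bis(benzyloxy)phenoxide of ring D is the only nucleophile.

Step 16
Reactants: 28 ABCDE aldehyde
Product: 30 ABCDE phenol 2-(ABCD-aryloxy)-4,6-bis(benzyloxy)phenol, via aryl formate 29 (not isolated)
Conditions: mCPBA, CH2Cl2, 0 °C; then K2CO3, MeOH/THF, rt
Reagents that add atoms: meta-chloroperoxybenzoic acid (mCPBA), O=C(OO)c1cccc(Cl)c1
Why: Baeyer–Villiger oxidation of the 2,4,6-trioxygenated aldehyde and methanolysis uncover the ring E hydroxyl next to the D–O–E ether.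

Step 17
Reactants: 30 ABCDE phenol; 6 4-bromo-2,6-bis(benzyloxy)benzaldehyde
Product: 31 ABCDEF aldehyde 2,6-bis(benzyloxy)-4-(ABCDE-aryloxy)benzaldehyde
Conditions: CuI (20 mol%), picolinic acid (40 mol%), K3PO4, DMSO, 90 °C
Reagents that add atoms: none
Why: Ullmann-type diaryl ether synthesis between the hindered ring E phenoxide and the unhindered, formyl-activated bromide, as in steps 4 and 12.

Step 18
Reactants: 31 ABCDEF aldehyde
Product: 33 ABCDEF phenol 2,6-bis(benzyloxy)-4-(ABCDE-aryloxy)phenol, via aryl formate 32 (not isolated)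
Conditions: mCPBA, CH2Cl2, 0 °C; then K2CO3, MeOH/THF, rt
Reagents that add atoms: meta-chloroperoxybenzoic acid (mCPBA), O=C(OO)c1cccc(Cl)c1
Why: Baeyer–Villiger oxidation and formate methanolysis, as in step 5, give the ring F phenol.

Step 19
Reactants: 34 5-bromobenzene-1,2,3-triol
Product: 35 5-bromo-1,2,3-tris(benzyloxy)benzene
Conditions: BnBr (3.5 equiv), K2CO3, DMF, rt to 60 °C, N2
Reagents that add atoms: benzyl bromide, BrCc1ccccc1
Why: Williamson ether synthesis on all three phenols, run under nitrogen because the pyrogallol is air-sensitive in base.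

Step 20
Reactants: 33 ABCDEF phenol; 35 5-bromo-1,2,3-tris(benzyloxy)benzene
Product: 36 protected heptamer (sixteen benzyl ethers; ring C C3 methoxymethyl ether)
Conditions: CuI (20 mol%), picolinic acid (40 mol%), K3PO4, DMSO, 100 °C
Reagents that add atoms: none
Why: Ullmann-type diaryl ether synthesis; picolinate-ligated copper couples 2,6-disubstituted phenoxides with electron-rich, unhindered aryl bromides, and no other phenol or halide is present.

Step 21
Reactants: 36 protected heptamer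
Product: 37 hexadeca-O-benzyl heptamer with free ring C C3 hydroxyl
Conditions: HCl (conc., cat.), MeOH/THF, 50 °C
Reagents that add atoms: none
Why: Acid-catalysed acetal exchange with methanol frees the ring C C3 hydroxyl; benzyl and diaryl ethers are stable to dilute HCl.

Step 22
Reactants: 37 hexadeca-O-benzyl heptamer
Product: 38 CNP0351377.0
Conditions: H2 (1 atm), Pd/C, THF/MeOH, rt, degassed work-up
Reagents that add atoms: none
Why: Palladium-catalysed hydrogenolysis cleaves all sixteen benzylic C–O bonds while diaryl ether bonds stay intact; the target is achiral, so no stereocontrol is needed.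

**Compound list**

1 | 2,4,6-trihydroxybenzaldehyde | O=Cc1c(O)cc(O)cc1O | starting material
2 | 2,4,6-tris(benzyloxy)benzaldehyde | O=Cc2c(OCc1ccccc1)cc(OCc1ccccc1)cc2OCc1ccccc1 | intermediate
3 | 2,4,6-tris(benzyloxy)phenyl formate (not isolated) | O=COc2c(OCc1ccccc1)cc(OCc1ccccc1)cc2OCc1ccccc1 | intermediate
4 | 2,4,6-tris(benzyloxy)phenol | Oc2c(OCc1ccccc1)cc(OCc1ccccc1)cc2OCc1ccccc1 | intermediate
5 | 4-bromo-2,6-difluorobenzaldehyde | O=Cc1c(F)cc(Br)cc1F | starting material
6 | 4-bromo-2,6-bis(benzyloxy)benzaldehyde | O=Cc2c(OCc1ccccc1)cc(Br)cc2OCc1ccccc1 | intermediate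
7 | AB aldehyde, 2,6-bis(benzyloxy)-4-[2,4,6-tris(benzyloxy)phenoxy]benzaldehyde | O=Cc2c(OCc1ccccc1)cc(Oc3c(OCc1ccccc1)cc(OCc1ccccc1)cc3OCc1ccccc1)cc2OCc1ccccc1 | intermediate
8 | AB formate (not isolated) | O=COc2c(OCc1ccccc1)cc(Oc3c(OCc1ccccc1)cc(OCc1ccccc1)cc3OCc1ccccc1)cc2OCc1ccccc1 | intermediate
9 | AB phenol, 2,6-bis(benzyloxy)-4-[2,4,6-tris(benzyloxy)phenoxy]phenol | Oc2c(OCc1ccccc1)cc(Oc3c(OCc1ccccc1)cc(OCc1ccccc1)cc3OCc1ccccc1)cc2OCc1ccccc1 | intermediate
10 | trichloroethylene | ClC=C(Cl)Cl | starting material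
11 | (E)-1,2-dichloroethenyl ether of AB phenol | Cl/C=C(/Cl)Oc2c(OCc1ccccc1)cc(Oc3c(OCc1ccccc1)cc(OCc1ccccc1)cc3OCc1ccccc1)cc2OCc1ccccc1 | intermediate
12 | squaric acid | OC1=C(O)C(=O)C1=O | starting material
13 | dibenzyl squarate, 3,4-bis(benzyloxy)cyclobut-3-ene-1,2-dione | O=C2C(=O)C(OCc1ccccc1)=C2OCc1ccccc1 | intermediate
14 | chloroethynyl ether of AB phenol (not isolated) | ClC#COc2c(OCc1ccccc1)cc(Oc3c(OCc1ccccc1)cc(OCc1ccccc1)cc3OCc1ccccc1)cc2OCc1ccccc1 | intermediate
15 | lithium (AB-aryloxy)acetylide (not isolated) | [Li]C#COc2c(OCc1ccccc1)cc(Oc3c(OCc1ccccc1)cc(OCc1ccccc1)cc3OCc1ccccc1)cc2OCc1ccccc1 | intermediate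
16 | racemic 4-[(AB-aryloxy)ethynyl]-2,3-bis(benzyloxy)-4-hydroxycyclobut-2-en-1-one | O=C4C(OCc1ccccc1)=C(OCc1ccccc1)C4(O)C#COc2c(OCc1ccccc1)cc(Oc3c(OCc1ccccc1)cc(OCc1ccccc1)cc3OCc1ccccc1)cc2OCc1ccccc1 | intermediate
17 | racemic 4-[(AB-aryloxy)ethynyl]-2,3-bis(benzyloxy)-4-(methoxymethoxy)cyclobut-2-en-1-one | O=C4C(OCc1ccccc1)=C(OCc1ccccc1)C4(OCOC)C#COc2c(OCc1ccccc1)cc(Oc3c(OCc1ccccc1)cc(OCc1ccccc1)cc3OCc1ccccc1)cc2OCc1ccccc1 | intermediate
18 | racemic 4-[(Z)-2-(AB-aryloxy)ethenyl]-2,3-bis(benzyloxy)-4-(methoxymethoxy)cyclobut-2-en-1-one (key-step precursor) | O=C4C(OCc1ccccc1)=C(OCc1ccccc1)C4(OCOC)/C=C\Oc2c(OCc1ccccc1)cc(Oc3c(OCc1ccccc1)cc(OCc1ccccc1)cc3OCc1ccccc1)cc2OCc1ccccc1 | intermediate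
19 | (3Z,5Z)-6-(AB-aryloxy)-2,3-bis(benzyloxy)-4-(methoxymethoxy)hexa-1,3,5-trien-1-one, dienylketene (not isolated) | O=C=C(OCc1ccccc1)/C(OCc1ccccc1)=C(/OCOC)\C=C/Oc2c(OCc1ccccc1)cc(Oc3c(OCc1ccccc1)cc(OCc1ccccc1)cc3OCc1ccccc1)cc2OCc1ccccc1 | intermediate
20 | racemic 6-(AB-aryloxy)-2,3-bis(benzyloxy)-4-(methoxymethoxy)cyclohexa-2,4-dien-1-one (not isolated) | O=C4C(OCc1ccccc1)=C(OCc1ccccc1)C(OCOC)=CC4Oc2c(OCc1ccccc1)cc(Oc3c(OCc1ccccc1)cc(OCc1ccccc1)cc3OCc1ccccc1)cc2OCc1ccccc1 | intermediate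
21 | ABC phenol, 2-(AB-aryloxy)-5,6-bis(benzyloxy)-4-(methoxymethoxy)phenol (key-step product) | Oc4c(OCc1ccccc1)c(OCc1ccccc1)c(OCOC)cc4Oc2c(OCc1ccccc1)cc(Oc3c(OCc1ccccc1)cc(OCc1ccccc1)cc3OCc1ccccc1)cc2OCc1ccccc1 | intermediate
22 | ABCD aldehyde, 2,6-bis(benzyloxy)-4-(ABC-aryloxy)benzaldehyde | O=Cc5c(OCc1ccccc1)cc(Oc4c(OCc1ccccc1)c(OCc1ccccc1)c(OCOC)cc4Oc2c(OCc1ccccc1)cc(Oc3c(OCc1ccccc1)cc(OCc1ccccc1)cc3OCc1ccccc1)cc2OCc1ccccc1)cc5OCc1ccccc1 | intermediate
23 | ABCD formate (not isolated) | O=COc5c(OCc1ccccc1)cc(Oc4c(OCc1ccccc1)c(OCc1ccccc1)c(OCOC)cc4Oc2c(OCc1ccccc1)cc(Oc3c(OCc1ccccc1)cc(OCc1ccccc1)cc3OCc1ccccc1)cc2OCc1ccccc1)cc5OCc1ccccc1 | intermediate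
24 | ABCD phenol, 2,6-bis(benzyloxy)-4-(ABC-aryloxy)phenol | Oc5c(OCc1ccccc1)cc(Oc4c(OCc1ccccc1)c(OCc1ccccc1)c(OCOC)cc4Oc2c(OCc1ccccc1)cc(Oc3c(OCc1ccccc1)cc(OCc1ccccc1)cc3OCc1ccccc1)cc2OCc1ccccc1)cc5OCc1ccccc1 | intermediate
25 | 1,3-bis(benzyloxy)-5-bromobenzene | Brc2cc(OCc1ccccc1)cc(OCc1ccccc1)c2 | starting material
26 | N-[2-bromo-4,6-bis(benzyloxy)benzylidene]-N-methylmethanaminium chloride (not isolated) | C[N+](C)=Cc2c(Br)cc(OCc1ccccc1)cc2OCc1ccccc1.[Cl-] | intermediate
27 | 2-bromo-4,6-bis(benzyloxy)benzaldehyde | O=Cc2c(Br)cc(OCc1ccccc1)cc2OCc1ccccc1 | intermediate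
28 | ABCDE aldehyde, 2-(ABCD-aryloxy)-4,6-bis(benzyloxy)benzaldehyde | O=Cc6c(OCc1ccccc1)cc(OCc1ccccc1)cc6Oc5c(OCc1ccccc1)cc(Oc4c(OCc1ccccc1)c(OCc1ccccc1)c(OCOC)cc4Oc2c(OCc1ccccc1)cc(Oc3c(OCc1ccccc1)cc(OCc1ccccc1)cc3OCc1ccccc1)cc2OCc1ccccc1)cc5OCc1ccccc1 | intermediate
29 | ABCDE formate (not isolated) | O=COc6c(OCc1ccccc1)cc(OCc1ccccc1)cc6Oc5c(OCc1ccccc1)cc(Oc4c(OCc1ccccc1)c(OCc1ccccc1)c(OCOC)cc4Oc2c(OCc1ccccc1)cc(Oc3c(OCc1ccccc1)cc(OCc1ccccc1)cc3OCc1ccccc1)cc2OCc1ccccc1)cc5OCc1ccccc1 | intermediate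
30 | ABCDE phenol, 2-(ABCD-aryloxy)-4,6-bis(benzyloxy)phenol | Oc6c(OCc1ccccc1)cc(OCc1ccccc1)cc6Oc5c(OCc1ccccc1)cc(Oc4c(OCc1ccccc1)c(OCc1ccccc1)c(OCOC)cc4Oc2c(OCc1ccccc1)cc(Oc3c(OCc1ccccc1)cc(OCc1ccccc1)cc3OCc1ccccc1)cc2OCc1ccccc1)cc5OCc1ccccc1 | intermediate
31 | ABCDEF aldehyde, 2,6-bis(benzyloxy)-4-(ABCDE-aryloxy)benzaldehyde | O=Cc7c(OCc1ccccc1)cc(Oc6c(OCc1ccccc1)cc(OCc1ccccc1)cc6Oc5c(OCc1ccccc1)cc(Oc4c(OCc1ccccc1)c(OCc1ccccc1)c(OCOC)cc4Oc2c(OCc1ccccc1)cc(Oc3c(OCc1ccccc1)cc(OCc1ccccc1)cc3OCc1ccccc1)cc2OCc1ccccc1)cc5OCc1ccccc1)cc7OCc1ccccc1 | intermediate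
32 | ABCDEF formate (not isolated) | O=COc7c(OCc1ccccc1)cc(Oc6c(OCc1ccccc1)cc(OCc1ccccc1)cc6Oc5c(OCc1ccccc1)cc(Oc4c(OCc1ccccc1)c(OCc1ccccc1)c(OCOC)cc4Oc2c(OCc1ccccc1)cc(Oc3c(OCc1ccccc1)cc(OCc1ccccc1)cc3OCc1ccccc1)cc2OCc1ccccc1)cc5OCc1ccccc1)cc7OCc1ccccc1 | intermediate
33 | ABCDEF phenol, 2,6-bis(benzyloxy)-4-(ABCDE-aryloxy)phenol | Oc7c(OCc1ccccc1)cc(Oc6c(OCc1ccccc1)cc(OCc1ccccc1)cc6Oc5c(OCc1ccccc1)cc(Oc4c(OCc1ccccc1)c(OCc1ccccc1)c(OCOC)cc4Oc2c(OCc1ccccc1)cc(Oc3c(OCc1ccccc1)cc(OCc1ccccc1)cc3OCc1ccccc1)cc2OCc1ccccc1)cc5OCc1ccccc1)cc7OCc1ccccc1 | intermediate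
34 | 5-bromobenzene-1,2,3-triol | Oc1cc(Br)cc(O)c1O | starting material
35 | 5-bromo-1,2,3-tris(benzyloxy)benzene | Brc2cc(OCc1ccccc1)c(OCc1ccccc1)c(OCc1ccccc1)c2 | intermediate
36 | protected heptamer (sixteen benzyl ethers, ring C C3 methoxymethyl ether) | c1ccccc1COc8c(OCc1ccccc1)cc(Oc7c(OCc1ccccc1)cc(Oc6c(OCc1ccccc1)cc(OCc1ccccc1)cc6Oc5c(OCc1ccccc1)cc(Oc4c(OCc1ccccc1)c(OCc1ccccc1)c(OCOC)cc4Oc2c(OCc1ccccc1)cc(Oc3c(OCc1ccccc1)cc(OCc1ccccc1)cc3OCc1ccccc1)cc2OCc1ccccc1)cc5OCc1ccccc1)cc7OCc1ccccc1)cc8OCc1ccccc1 | intermediate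
37 | hexadeca-O-benzyl heptamer with free ring C C3 hydroxyl | c1ccccc1COc8c(OCc1ccccc1)cc(Oc7c(OCc1ccccc1)cc(Oc6c(OCc1ccccc1)cc(OCc1ccccc1)cc6Oc5c(OCc1ccccc1)cc(Oc4c(OCc1ccccc1)c(OCc1ccccc1)c(O)cc4Oc2c(OCc1ccccc1)cc(Oc3c(OCc1ccccc1)cc(OCc1ccccc1)cc3OCc1ccccc1)cc2OCc1ccccc1)cc5OCc1ccccc1)cc7OCc1ccccc1)cc8OCc1ccccc1 | intermediate
38 | CNP0351377.0 | Oc1cc(O)c(Oc2cc(O)c(Oc3cc(O)c(O)c(O)c3Oc3cc(O)c(Oc4cc(O)cc(O)c4Oc4cc(O)c(Oc5cc(O)c(O)c(O)c5)c(O)c4)c(O)c3)c(O)c2)c(O)c1 | target

**Summary**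

Total steps: 22. Longest linear sequence: 18 steps (steps 1, 2, 4, 5, 6, 8–13, 15–18, 20–22).

Steps most likely to fail:

1. Step 11. The ketene may close slowly because the bulky aryloxy group lies on the inner side of the reacting vinyl terminus and the acetal crowds the same region; the ketene would then be lost to dimerisation or to capture by trace nucleophiles. The fallback keeps the ring construction but changes the substrate and the way the two para oxygens are told apart. It sets out from carbinol 16, which is semi-hydrogenated over the Lindlar catalyst to the free (Z)-alkenyl carbinol F1. Heating F1 in degassed toluene should open it to the hydroxy dienylketene F2, which closes to the hydroxy dienone F3 and aromatises by proton shift to the hydroquinone F4; this is the free-hydroxyl form of the rearrangement, less crowded at the carbinol carbon. In F4 the hydroxyl at C3 of ring C (neighbours H and OBn) should be alkylated by MOMCl (1 equiv) and iPr2NEt at low temperature in preference to the C6 hydroxyl (neighbours OBn and the AB aryloxy group), which returns the route at 21.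

2. Step 12. Copper-mediated C–O bond formation at the most crowded phenoxide of the route may be slow, with competing oxidation of the electron-rich phenoxide and hydrodebromination of 6. The fallback sets out from 21 and uses metal-free SNAr with 2,4,6-trifluorobenzaldehyde (K2CO3, DMF, rt), in which the bulky phenoxide should attack the unhindered carbon para to the formyl group to give 2,6-difluoro-4-(ABC-aryloxy)benzaldehyde F5. Sodium benzyloxide (2 equiv, THF) then replaces both ortho fluorides as in step 3, and the route is rejoined at 22.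

3. Step 20. Coupling of an electron-rich, non-activated bromide with the hindered phenoxide of a hexameric substrate may stall, leaving unreacted phenol and reduced bromide. The fallback sets out from 33 and couples it with the activated bromide 6 under the conditions of step 17 to give the heptameric aldehyde F6. Baeyer–Villiger oxidation gives the heptameric formate F7, methanolysis gives the ring G phenol F8, and benzylation of F8 (BnBr, K2CO3, DMF) returns the route at 36.

**Further compounds**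

F1 | step 11 | racemic 4-[(Z)-2-(AB-aryloxy)ethenyl]-2,3-bis(benzyloxy)-4-hydroxycyclobut-2-en-1-one | O=C4C(OCc1ccccc1)=C(OCc1ccccc1)C4(O)/C=C\Oc2c(OCc1ccccc1)cc(Oc3c(OCc1ccccc1)cc(OCc1ccccc1)cc3OCc1ccccc1)cc2OCc1ccccc1
F2 | step 11 | (3Z,5Z)-6-(AB-aryloxy)-2,3-bis(benzyloxy)-4-hydroxyhexa-1,3,5-trien-1-one | O=C=C(OCc1ccccc1)/C(OCc1ccccc1)=C(/O)\C=C/Oc2c(OCc1ccccc1)cc(Oc3c(OCc1ccccc1)cc(OCc1ccccc1)cc3OCc1ccccc1)cc2OCc1ccccc1
F3 | step 11 | racemic 6-(AB-aryloxy)-2,3-bis(benzyloxy)-4-hydroxycyclohexa-2,4-dien-1-one | O=C4C(OCc1ccccc1)=C(OCc1ccccc1)C(O)=CC4Oc2c(OCc1ccccc1)cc(Oc3c(OCc1ccccc1)cc(OCc1ccccc1)cc3OCc1ccccc1)cc2OCc1ccccc1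
F4 | step 11 | 5-(AB-aryloxy)-2,3-bis(benzyloxy)benzene-1,4-diol | Oc4c(OCc1ccccc1)c(OCc1ccccc1)c(O)cc4Oc2c(OCc1ccccc1)cc(Oc3c(OCc1ccccc1)cc(OCc1ccccc1)cc3OCc1ccccc1)cc2OCc1ccccc1
F5 | step 12 | 2,6-difluoro-4-(ABC-aryloxy)benzaldehyde | O=Cc5c(F)cc(Oc4c(OCc1ccccc1)c(OCc1ccccc1)c(OCOC)cc4Oc2c(OCc1ccccc1)cc(Oc3c(OCc1ccccc1)cc(OCc1ccccc1)cc3OCc1ccccc1)cc2OCc1ccccc1)cc5F
F6 | step 20 | heptameric aldehyde, 2,6-bis(benzyloxy)-4-(ABCDEF-aryloxy)benzaldehyde | O=Cc8c(OCc1ccccc1)cc(Oc7c(OCc1ccccc1)cc(Oc6c(OCc1ccccc1)cc(OCc1ccccc1)cc6Oc5c(OCc1ccccc1)cc(Oc4c(OCc1ccccc1)c(OCc1ccccc1)c(OCOC)cc4Oc2c(OCc1ccccc1)cc(Oc3c(OCc1ccccc1)cc(OCc1ccccc1)cc3OCc1ccccc1)cc2OCc1ccccc1)cc5OCc1ccccc1)cc7OCc1ccccc1)cc8OCc1ccccc1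
F7 | step 20 | heptameric formate, 2,6-bis(benzyloxy)-4-(ABCDEF-aryloxy)phenyl formate | O=COc8c(OCc1ccccc1)cc(Oc7c(OCc1ccccc1)cc(Oc6c(OCc1ccccc1)cc(OCc1ccccc1)cc6Oc5c(OCc1ccccc1)cc(Oc4c(OCc1ccccc1)c(OCc1ccccc1)c(OCOC)cc4Oc2c(OCc1ccccc1)cc(Oc3c(OCc1ccccc1)cc(OCc1ccccc1)cc3OCc1ccccc1)cc2OCc1ccccc1)cc5OCc1ccccc1)cc7OCc1ccccc1)cc8OCc1ccccc1
F8 | step 20 | ring G phenol, 2,6-bis(benzyloxy)-4-(ABCDEF-aryloxy)phenol | Oc8c(OCc1ccccc1)cc(Oc7c(OCc1ccccc1)cc(Oc6c(OCc1ccccc1)cc(OCc1ccccc1)cc6Oc5c(OCc1ccccc1)cc(Oc4c(OCc1ccccc1)c(OCc1ccccc1)c(OCOC)cc4Oc2c(OCc1ccccc1)cc(Oc3c(OCc1ccccc1)cc(OCc1ccccc1)cc3OCc1ccccc1)cc2OCc1ccccc1)cc5OCc1ccccc1)cc7OCc1ccccc1)cc8OCc1ccccc1
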